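The rings are numbered from C1 (OMe) to C6 (bridging O) in ring A and from C1' (bridging O) to C6' (OH) in ring B. The feature exploited is the pair of C–H positions at C3 (ring A) and C3' (ring B). Each lies between two bromines and para to an oxygenated carbon (C6, C6'), so each marks a departed amino group. One bromination of a diamino diaryl ether installs the bromines at C2, C4, C2' and C4' together, and double hydrodediazoniation then removes both nitrogens. The precursor carries a benzyl ether at C6' and already holds the C5' bromine, because a phenol bromination after deamination could also strike the vacated C3'.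

Key step: step 5

Remark on locants: the target locants are used for all intermediates. Ring A is C1 OMe, C2 Br, C3 H, C4 Br, C5 H, C6 O. Ring B is C1' O, C2' Br, C3' H, C4' Br, C5' Br, C6' OH.

Remark on the chemistry (assumption): the target has no stereocentre and rotation about the diaryl ether bonds is taken as free. No stereochemical element has to be set, and the SMILES carry no stereo descriptors.

Step 1
Reactants: 1 4-nitrocatechol
Product: 2 3-bromo-5-nitrobenzene-1,2-diol
Conditions: Br2 (1.0 equiv), NaOAc, AcOH, 15–20 °C
Reagents that add atoms: bromine, BrBr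
Why: Electrophilic aromatic bromination should be steered by the more acidic hydroxyl para to nitro, which is partly ionised in the acetate buffer and whose only open ortho or para carbon is the future C5', a site that is also meta to nitro, the same pattern as vanillin to 5-bromovanillin.

Step 2
Reactants: 2 3-bromo-5-nitrobenzene-1,2-diol; 3 benzyl bromide
Product: 4 2-(benzyloxy)-3-bromo-5-nitrophenol
Conditions: KHCO3 (1.1 equiv), DMF, 40 °C
Reagents that add atoms: none
Why: In this Williamson ether synthesis the weak base ionises only the hydroxyl conjugated with nitro (and further acidified by the ortho bromine), so that oxygen is benzylated and the hydroxyl meta to nitro stays free, as known for mono-alkylation of 4-nitrocatechol and 3,4-dihydroxybenzaldehyde.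

Step 3
Reactants: 4 2-(benzyloxy)-3-bromo-5-nitrophenol; 5 1-fluoro-2-methoxy-4-nitrobenzene
Product: 6 2-(benzyloxy)-1-bromo-3-(2-methoxy-4-nitrophenoxy)-5-nitrobenzene
Conditions: K2CO3, DMF, 90 °C
Reagents that add atoms: none
Why: In this nucleophilic aromatic substitution (SNAr, addition–elimination) the phenoxide of 4 adds to the C–F carbon of 5, the para nitro group stabilises the Meisenheimer adduct and fluoride leaves, while the C–Br bond of 4 is meta to its nitro group and therefore inert, and no bromine yet crowds the new ether.

Step 4
Reactants: 6 2-(benzyloxy)-1-bromo-3-(2-methoxy-4-nitrophenoxy)-5-nitrobenzene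
Product: 7 4-[5-amino-2-(benzyloxy)-3-bromophenoxy]-3-methoxyaniline
Conditions: Fe powder, AcOH–EtOH–H2O, 65 °C; crude product used at once
Reagents that add atoms: none
Why: Béchamp-type reduction with iron in acetic acid converts both nitro groups to amines and, unlike catalytic hydrogenation, leaves the aryl bromide and the benzyl ether untouched.

Step 5
Reactants: 7 4-[5-amino-2-(benzyloxy)-3-bromophenoxy]-3-methoxyaniline
Product: 8 4-[3-amino-6-(benzyloxy)-2,4,5-tribromophenoxy]-2,6-dibromo-3-methoxyaniline
Conditions: Br2 (4.1 equiv), NaOAc (5 equiv), AcOH, 10–20 °C, dark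
Reagents that add atoms: bromine, BrBr
Why: Each of the four events is an electrophilic aromatic substitution in which Br2 attacks a carbon next to a free amino group, the arenium ion is stabilised in its iminium form, and acetate removes the proton. The closest known reaction type is the exhaustive ortho-bromination of para-blocked anilines, for example p-anisidine to 2,6-dibromo-4-methoxyaniline. No ring is closed and no stereocentre is formed. The step needs site selectivity among the five open core positions of 7 (C2, C4, C5, C2', C4') and against the benzyl phenyl ring; on each ring nitrogen outranks the oxygen donors, and because C6 and C6' (para to nitrogen) are occupied by oxygen, substitution can go only to the two carbons beside nitrogen, a preference that OMe reinforces at C2 and C4 and the bridging oxygen at C2' and C4'. The only core carbon left over, C5, is meta to both NH2 and OMe on a ring that by then carries two bromines, and C5' is already filled, so a fifth substitution has no easy outlet. NaOAc takes up HBr, which keeps the weakly basic bromoanilines unprotonated for the later substitutions and shields the benzyl ether from HBr in AcOH.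

Step 6
Reactants: 8 4-[3-amino-6-(benzyloxy)-2,4,5-tribromophenoxy]-2,6-dibromo-3-methoxyaniline
Product: 10 3-(benzyloxy)-1,2,5-tribromo-4-(3,5-dibromo-2-methoxyphenoxy)benzene, via bis(diazonium) ditosylate 9 (not isolated)
Conditions: t-BuONO (2.6 equiv), p-TsOH·H2O (3 equiv), THF–MeCN, 0 °C; then 50% aq H3PO2, Cu2O (cat.), 0 °C to rt
Reagents that add atoms: none
Why: This is diazotisation followed by hydrodediazoniation, in which an alkyl nitrite with a soluble strong acid nitrosates even these weakly basic 2,6-dibromoanilines and H3PO2 reduces the electron-poor diazonium groups through a Cu2O-initiated aryl radical chain, as in the passage from 2,4,6-tribromoaniline to 1,3,5-tribromobenzene; chloride is excluded so that no bromine ortho to N2+ is exchanged, and the acid is too mild to cleave the benzyl ether.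

Step 7
Reactants: 10 3-(benzyloxy)-1,2,5-tribromo-4-(3,5-dibromo-2-methoxyphenoxy)benzene
Product: 12 2,3,5-tribromo-6-(3,5-dibromo-2-methoxyphenoxy)phenol, via aryloxydichloroborane 11 (not isolated)
Conditions: BCl3 (2.5 equiv), C6HMe5 (3 equiv), CH2Cl2, −78 °C; then H2O
Reagents that add atoms: none
Why: In this Lewis acid mediated benzyl ether cleavage BCl3 binds the ether oxygen and the benzyl cation is passed to pentamethylbenzene by Friedel–Crafts alkylation, so it cannot re-attack either ring; at −78 °C the aryl methyl ether and the five C–Br bonds (which hydrogenolysis would endanger) should remain, and water then hydrolyses the B–O bond.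

Compound list
1 | 4-nitrocatechol (4-nitrobenzene-1,2-diol) | Oc1ccc([N+](=O)[O-])cc1O | starting material
2 | 3-bromo-5-nitrobenzene-1,2-diol | Oc1cc([N+](=O)[O-])cc(Br)c1O | intermediate
3 | benzyl bromide | BrCc1ccccc1 | starting material
4 | 2-(benzyloxy)-3-bromo-5-nitrophenol | Oc1cc([N+](=O)[O-])cc(Br)c1OCc1ccccc1 | intermediate
5 | 1-fluoro-2-methoxy-4-nitrobenzene | COc1cc([N+](=O)[O-])ccc1F | starting material
6 | 2-(benzyloxy)-1-bromo-3-(2-methoxy-4-nitrophenoxy)-5-nitrobenzene | COc1cc([N+](=O)[O-])ccc1Oc1cc([N+](=O)[O-])cc(Br)c1OCc1ccccc1 | intermediate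
7 | 4-[5-amino-2-(benzyloxy)-3-bromophenoxy]-3-methoxyaniline | COc1cc(N)ccc1Oc1cc(N)cc(Br)c1OCc1ccccc1 | intermediate
8 | 4-[3-amino-6-(benzyloxy)-2,4,5-tribromophenoxy]-2,6-dibromo-3-methoxyaniline | COc1c(Br)c(N)c(Br)cc1Oc1c(Br)c(N)c(Br)c(Br)c1OCc1ccccc1 | intermediate
9 | 4-[6-(benzyloxy)-2,4,5-tribromo-3-diazoniophenoxy]-2,6-dibromo-3-methoxybenzenediazonium bis(4-methylbenzenesulfonate) | COc1c(Br)c([N+]#N)c(Br)cc1Oc1c(Br)c([N+]#N)c(Br)c(Br)c1OCc1ccccc1.Cc1ccc(cc1)S([O-])(=O)=O.Cc1ccc(cc1)S([O-])(=O)=O | intermediate
10 | 3-(benzyloxy)-1,2,5-tribromo-4-(3,5-dibromo-2-methoxyphenoxy)benzene | COc1c(Br)cc(Br)cc1Oc1c(Br)cc(Br)c(Br)c1OCc1ccccc1 | intermediate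
11 | dichloro[2,3,5-tribromo-6-(3,5-dibromo-2-methoxyphenoxy)phenoxy]borane | COc1c(Br)cc(Br)cc1Oc1c(Br)cc(Br)c(Br)c1OB(Cl)Cl | intermediate
12 | 2,3,5-tribromo-6-(3,5-dibromo-2-methoxyphenoxy)phenol (CNP0282108.0) | COc1c(Br)cc(Br)cc1Oc1c(Br)cc(Br)c(Br)c1O | target

Total step count: 7
Longest linear sequence: 7 steps (1 → 2 → 4 → 6 → 7 → 8 → 10 → 12)

Steps most likely to fail

**Step 5.**
- What may go wrong:
  - Bromine may oxidise the electron-rich para-alkoxyaniline rings (ipso attack para to nitrogen, then collapse to quinone-imine-type material) in competition with substitution.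
  - The reaction may stall after two or three substitutions at the carbons wedged between two substituents (C2, C2', C4'), which would leave mixtures that are hard to separate.
- The fallback brominates ring by ring and finishes ring B before the ether bond is made. It sets out from 4 and comes back at 8. Fe in AcOH–EtOH–H2O reduces 4 to 5-amino-2-(benzyloxy)-3-bromophenol F1. Br2 (2 equiv) with NaOAc in AcOH should then give 3-amino-6-(benzyloxy)-2,4,5-tribromophenol F2, because NH2 and the free OH both point to C2' and C4'. The phenoxide of F2 (K2CO3, DMF, 100 °C) displaces fluoride from 5 to give 4-(benzyloxy)-2,3,6-tribromo-5-(2-methoxy-4-nitrophenoxy)aniline F3; the amine flanked by two bromines is not nucleophilic and does not compete. Fe in AcOH–EtOH–H2O gives 4-[3-amino-6-(benzyloxy)-2,4,5-tribromophenoxy]-3-methoxyaniline F4. Br2 (2 equiv) with NaOAc in AcOH then has a single aniline ring left to brominate and gives 8.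

**Step 6.**
- What may go wrong:
  - With two diazonium groups to be reduced in one flask, one of them may leave by a competing path. Possible paths are capture of the aryl cation or radical by water, tosylate or solvent, and azo coupling with amine that is not yet diazotised.
  - Long acid contact may begin to loosen the benzyl ether.
- The fallback replaces N2+ by iodine and then removes iodine by chemoselective metalation. It sets out from 8 and comes back at 10. Salt 9 is made as in step 6 and treated with aqueous KI in a catalyst-free Sandmeyer-type iodo-dediazoniation. This should give 1-(benzyloxy)-2,3,5-tribromo-6-(3,5-dibromo-4-iodo-2-methoxyphenoxy)-4-iodobenzene F5. i-PrMgCl (2.1 equiv, THF, −78 to −40 °C) exchanges the two C–I bonds far faster than any C–Br bond and gives the bis(arylmagnesium chloride) F6. F6 is kept cold to suppress aryne formation and is protonated with dilute HCl to give 10.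

**Step 1.**
- What may go wrong:
  - The other hydroxyl may direct part of the bromination to the carbons ortho to nitro.
  - Double bromination may occur.
  - The catechol may be oxidised to an ortho-quinone.
- The fallback makes the diaryl ether first, so that only one hydroxyl remains to direct. It sets out from 1 and comes back at 6. With both hydroxyls of 1 ionised (KOH, 2.0 equiv, DMSO), the far more basic oxygen meta to nitro should be the one that attacks 5 (SNAr, 60 °C). After acidification with HCl this gives 2-(2-methoxy-4-nitrophenoxy)-4-nitrophenol F7. In F7 the single phenol has nitro on its para carbon and the ether on one ortho carbon, so Br2 with NaOAc in AcOH can reach only C5' and should give 2-bromo-6-(2-methoxy-4-nitrophenoxy)-4-nitrophenol F8. Benzylation with 3 (K2CO3, DMF, 50 °C) gives 6.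

Further compounds
F1 | step 5 | 5-amino-2-(benzyloxy)-3-bromophenol | Nc1cc(O)c(OCc2ccccc2)c(Br)c1
F2 | step 5 | 3-amino-6-(benzyloxy)-2,4,5-tribromophenol | Nc1c(Br)c(O)c(OCc2ccccc2)c(Br)c1Br
F3 | step 5 | 4-(benzyloxy)-2,3,6-tribromo-5-(2-methoxy-4-nitrophenoxy)aniline | COc1cc([N+](=O)[O-])ccc1Oc1c(Br)c(N)c(Br)c(Br)c1OCc1ccccc1
F4 | step 5 | 4-[3-amino-6-(benzyloxy)-2,4,5-tribromophenoxy]-3-methoxyaniline | COc1cc(N)ccc1Oc1c(Br)c(N)c(Br)c(Br)c1OCc1ccccc1
F5 | step 6 | 1-(benzyloxy)-2,3,5-tribromo-6-(3,5-dibromo-4-iodo-2-methoxyphenoxy)-4-iodobenzene | COc1c(Br)c(I)c(Br)cc1Oc1c(Br)c(I)c(Br)c(Br)c1OCc1ccccc1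
F6 | step 6 | bis(arylmagnesium chloride) derived from F5 by exchange of both iodines | COc1c(Br)c([Mg]Cl)c(Br)cc1Oc1c(Br)c([Mg]Cl)c(Br)c(Br)c1OCc1ccccc1
F7 | step 1 | 2-(2-methoxy-4-nitrophenoxy)-4-nitrophenol | COc1cc([N+](=O)[O-])ccc1Oc1cc([N+](=O)[O-])ccc1O
F8 | step 1 | 2-bromo-6-(2-methoxy-4-nitrophenoxy)-4-nitrophenol | COc1cc([N+](=O)[O-])ccc1Oc1cc([N+](=O)[O-])cc(Br)c1O
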